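**Plan**

- Retrosynthesis: after removal of the six O-protecting groups, the flavanone is cut at the aryl ketone bond C4–C4a, then at the aryl ether bond O1–C2, which leads back to a cis-β-lactone. The lactone is cut at C2–C3 and at its acyl–oxygen bond into a (flavon-3-yl)ketene and a ring B aldehyde. The flavone-3-acetic acid is cut in its pyranone ring and at its aryl ketone bond back to phloroglucinol and succinic anhydride.
- Forward: the flavone pyranone ring closes first (aroyl transfer, cyclodehydration), the four-membered lactone joins ring B to the flavone, the ring A phenoxide opens it to form O1–C2, and ring C of the flavanone closes last by forming C4–C4a.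
- Enabling feature: ring A is a phloroglucinol ring, so in the aryl ether the oxygens that become O1, O5 and O7 stand 1,3,5. The two carbons flanking the O1-bearing carbon (future C8a) are equivalent, each is ortho or para to all three oxygens, and whichever attacks becomes C4a.
- Stereochemistry: C2 and C3 are both set in the alkaloid-catalysed ketene–aldehyde cycloaddition (cis, 3R,4R lactone). SN2 opening inverts the benzylic carbon, so the cis lactone gives the (2R,3S) acid and hence the 2,3-trans (2S,3R) flavanone, which is also the more stable isomer at C3. The ring closure creates no stereocentre.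
- Protection: five phenols as benzyl ethers; the ring B phenol as a tert-butyl carbonate, electron-withdrawing so that the benzylic C2–O bond resists ionisation, and hindered so that it is not passed on to the phenoxide that forms the ether bond.

Key step: step 9

Assumption: O-trimethylsilylquinine is taken to give the (3R,4R) lactone; if the first run shows the opposite sense, the pseudoenantiomeric O-trimethylsilylquinidine is used and nothing else changes.

In the step lines, Fl stands for the 5,7-bis(benzyloxy)-2-[4-(benzyloxy)phenyl]-4-oxo-4H-chromen-3-yl group; full names are in the compound list.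

**Route**

Step 1
Reactants: 1 phloroglucinol; 2 succinic anhydride
Product: 3 4-oxo-4-(2,4,6-trihydroxyphenyl)butanoic acid
Conditions: AlCl3 (3 equiv), PhNO2, rt → 60 °C; aq. HCl
Reagents that add atoms: none
Why: Friedel–Crafts acylation of the electron-rich triphenol by the AlCl3-activated anhydride; the three ring carbons are equivalent and the first acyl group deactivates the ring against a second.

Step 2
Reactants: 3 4-oxo-4-(2,4,6-trihydroxyphenyl)butanoic acid
Product: 4 benzyl 4-[2,4-bis(benzyloxy)-6-hydroxyphenyl]-4-oxobutanoate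
Conditions: BnBr (3.1 equiv), K2CO3, DMF, rt → 40 °C
Reagents that add atoms: benzyl bromide, BrCc1ccccc1
Why: Williamson-type O-alkylation in which the carboxylate and the two more accessible phenols are benzylated, whereas the last ortho hydroxyl, held in a hydrogen bond to the ketone, reacts far more slowly, as is usual for 2,4,6-trihydroxyphenyl ketones.

Step 3
Reactants: 4 benzyl 4-[2,4-bis(benzyloxy)-6-hydroxyphenyl]-4-oxobutanoate; 5 4-(benzyloxy)benzoyl chloride
Product: 6 benzyl 4-[2,4-bis(benzyloxy)-6-{[4-(benzyloxy)benzoyl]oxy}phenyl]-4-oxobutanoate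
Conditions: Et3N, DMAP (cat.), CH2Cl2, 0 °C → rt
Reagents that add atoms: none
Why: DMAP-catalysed O-acylation (nucleophilic catalysis) of the remaining chelated phenol by the aroyl chloride.

Step 4
Reactants: 6 benzyl 4-[2,4-bis(benzyloxy)-6-{[4-(benzyloxy)benzoyl]oxy}phenyl]-4-oxobutanoate
Product: 8 benzyl (Fl)acetate, via 1,3-diketone 7 (not isolated)
Conditions: LiN(SiMe3)2 (2.2 equiv), THF, −78 → 0 °C; AcOH; then p-TsOH·H2O (cat.), toluene, 80 °C
Reagents that add atoms: none
Why: Baker–Venkataraman rearrangement, in which the enolate of the aryl ketone (its α-methylene is much more acidic than that of the ester) takes over the aroyl group from the neighbouring phenol ester, followed by acid-catalysed cyclodehydration of the freed phenol onto the aroyl carbonyl, which closes the pyranone ring and leaves the CH2CO2Bn arm on C3 of the flavone.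

Step 5
Reactants: 8 benzyl (Fl)acetate
Product: 9 (Fl)acetic acid
Conditions: LiOH·H2O, THF/H2O, rt; then 1 M HCl
Reagents that add atoms: lithium hydroxide, [Li+].[OH-]
Why: Saponification of the unhindered benzyl ester by acyl–oxygen cleavage; the flavone and the aryl benzyl ethers are stable to LiOH at rt.

Step 6
Reactants: 9 (Fl)acetic acid
Product: 10 (Fl)acetyl chloride
Conditions: (COCl)2, DMF (cat.), CH2Cl2, 0 °C → rt; evaporate, use crude
Reagents that add atoms: oxalyl chloride, ClC(=O)C(Cl)=O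
Why: Chloroiminium (Vilsmeier-type) catalysis turns the acid into its chloride under neutral, non-aqueous conditions that leave the benzyl ethers and the flavone alone.

Step 7
Reactants: 10 (Fl)acetyl chloride; 11 tert-butyl (4-formylphenyl) carbonate
Product: 13 (3R,4R)-4-{4-[(tert-butoxycarbonyl)oxy]phenyl}-3-Fl-oxetan-2-one (cis), via ketene 12 (not isolated)
Conditions: O-trimethylsilylquinine (10 mol%), LiClO4 (2 equiv), iPr2NEt (2.5 equiv), 11 (1.5 equiv), CH2Cl2/Et2O, −78 °C, 10 added over 2 h
Reagents that add atoms: none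
Why: Cinchona alkaloid/Lewis acid-catalysed acyl halide–aldehyde cyclocondensation (formal ketene–aldehyde [2+2] cycloaddition), in which the tertiary amine adds to ketene 12 to give a Z ammonium enolate that attacks the LiClO4-activated aldehyde through a closed chair (Zimmerman–Traxler-type) transition state, placing the Fl and aryl groups cis, while the quinine framework shields one enolate face and so fixes both new stereocentres as 3R,4R before acyl substitution closes the four-membered ring and frees the catalyst.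

Step 8
Reactants: 13 (3R,4R)-4-{4-[(tert-butoxycarbonyl)oxy]phenyl}-3-Fl-oxetan-2-one; 14 3,5-bis(benzyloxy)phenol
Product: 15 (2R,3S)-3-[3,5-bis(benzyloxy)phenoxy]-3-{4-[(tert-butoxycarbonyl)oxy]phenyl}-2-Fl-propanoic acid
Conditions: 14 (2 equiv), Cs2CO3 (1 equiv), DMF, 0 °C → rt; cold 0.5 M HCl
Reagents that add atoms: none
Why: SN2 alkyl–oxygen cleavage of the strained β-lactone by a phenoxide (a mode known for simple β-lactones), in which the caesium phenoxide attacks the benzylic C4 anti to the ring oxygen so that this centre is inverted (4R lactone carbon to 3S ether carbon) while C3 is untouched, the leaving carboxylate cannot undergo β-elimination, the excess free phenol keeps the medium too weakly basic for α-deprotonation, acyl–oxygen attack is reversible, and the hindered tert-butyl carbonate resists transfer to the phenoxide.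

Step 9
Reactants: 15 (2R,3S)-3-[3,5-bis(benzyloxy)phenoxy]-3-{4-[(tert-butoxycarbonyl)oxy]phenyl}-2-Fl-propanoic acid
Product: 17 (2S,3R)-5,7-bis(benzyloxy)-2-{4-[(tert-butoxycarbonyl)oxy]phenyl}-3-Fl-chroman-4-one (2,3-trans), via mixed anhydride 16 (not isolated)
Conditions: (CF3CO)2O (3 equiv), CH2Cl2, 0 °C → rt; aq. NaHCO3
Reagents that add atoms: none
Why: Trifluoroacetic anhydride converts the acid into the mixed anhydride 16, whose alkyl-acyl carbon (trifluoroacetate being the better leaving group) is attacked by a ring carbon ortho to the ether oxygen of the 3,5-bis(benzyloxy)phenoxy group, and loss of a proton from the arenium ion gives the aryl ketone. This is an intramolecular Friedel–Crafts acylation, the standard closure of 3-aryloxypropanoic acids to chroman-4-ones and of 3-aryl-3-aryloxypropanoic acids to flavanones. The pyranone ring C closes in a six-membered mode in which the arene carbon adds to the trigonal acyl carbon with its C=O outside the new ring (6-exo-trig at the acyl carbon, the arene C4a=C8a bond lying inside the ring). No stereocentre is created and no bond to C2 or C3 is made or broken; should C3 enolise in the acidic medium, the trans-diequatorial isomer wanted is the more stable one. The step needs chemoselectivity for the aryl ether ring and integrity of the benzylic C2–O1 bond: the attacked carbon is activated by three oxygens (ortho to O1, ortho to one benzyloxy group, para to the other) and has an equivalent twin, the carbon between the two benzyloxy groups cannot reach the acyl carbon, the flavone rings are deactivated by their carbonyl, and the electron-withdrawing carbonate on ring B disfavours ionisation at C2.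

Step 10
Reactants: 17 (2S,3R)-5,7-bis(benzyloxy)-2-{4-[(tert-butoxycarbonyl)oxy]phenyl}-3-Fl-chroman-4-one
Product: 18 (2S,3R)-5,7-bis(benzyloxy)-2-(4-hydroxyphenyl)-3-Fl-chroman-4-one
Conditions: CF3CO2H/CH2Cl2 (1:4), 0 °C
Reagents that add atoms: none
Why: Acidolysis of the aryl tert-butyl carbonate (tert-butyl cation lost as isobutene, then decarboxylation) frees the ring B phenol, while the benzyl ethers and the flavanone, which holds its configuration in acid, should survive at 0 °C.

Step 11
Reactants: 18 (2S,3R)-5,7-bis(benzyloxy)-2-(4-hydroxyphenyl)-3-Fl-chroman-4-one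
Product: 19 (2S,3R)-5,7-dihydroxy-3-[5,7-dihydroxy-2-(4-hydroxyphenyl)-4-oxo-4H-chromen-3-yl]-2-(4-hydroxyphenyl)chroman-4-one (CNP0208264.1)
Conditions: H2 (1 atm), Pd/C (10 wt%), THF/MeOH, rt
Reagents that add atoms: none
Why: Heterogeneous catalytic hydrogenolysis of the five aryl benzyl ethers under neutral conditions at rt, where the tetrasubstituted flavone double bond, the aryl ketones and the base-sensitive flavanone stereocentres should stay untouched.

**Compound list**

1 | phloroglucinol (benzene-1,3,5-triol) | Oc1cc(O)cc(O)c1 | starting material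
2 | succinic anhydride | O=C1CCC(=O)O1 | starting material
3 | 4-oxo-4-(2,4,6-trihydroxyphenyl)butanoic acid | OC(=O)CCC(=O)c1c(O)cc(O)cc1O | intermediate
4 | benzyl 4-[2,4-bis(benzyloxy)-6-hydroxyphenyl]-4-oxobutanoate | O=C(CCC(=O)c1c(O)cc(OCc2ccccc2)cc1OCc1ccccc1)OCc1ccccc1 | intermediate
5 | 4-(benzyloxy)benzoyl chloride | O=C(Cl)c1ccc(OCc2ccccc2)cc1 | starting material
6 | benzyl 4-[2,4-bis(benzyloxy)-6-{[4-(benzyloxy)benzoyl]oxy}phenyl]-4-oxobutanoate | O=C(CCC(=O)c1c(OC(=O)c2ccc(OCc3ccccc3)cc2)cc(OCc2ccccc2)cc1OCc1ccccc1)OCc1ccccc1 | intermediate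
7 | benzyl 3-[2,4-bis(benzyloxy)-6-hydroxybenzoyl]-4-[4-(benzyloxy)phenyl]-4-oxobutanoate (racemic, enolisable 1,3-diketone) | O=C(CC(C(=O)c1c(O)cc(OCc2ccccc2)cc1OCc1ccccc1)C(=O)c1ccc(OCc2ccccc2)cc1)OCc1ccccc1 | intermediate
8 | benzyl 2-{5,7-bis(benzyloxy)-2-[4-(benzyloxy)phenyl]-4-oxo-4H-chromen-3-yl}acetate | O=C(Cc1c(-c2ccc(OCc3ccccc3)cc2)oc2cc(OCc3ccccc3)cc(OCc3ccccc3)c2c1=O)OCc1ccccc1 | intermediate
9 | 2-{5,7-bis(benzyloxy)-2-[4-(benzyloxy)phenyl]-4-oxo-4H-chromen-3-yl}acetic acid | OC(=O)Cc1c(-c2ccc(OCc3ccccc3)cc2)oc2cc(OCc3ccccc3)cc(OCc3ccccc3)c2c1=O | intermediate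
10 | 2-{5,7-bis(benzyloxy)-2-[4-(benzyloxy)phenyl]-4-oxo-4H-chromen-3-yl}acetyl chloride | ClC(=O)Cc1c(-c2ccc(OCc3ccccc3)cc2)oc2cc(OCc3ccccc3)cc(OCc3ccccc3)c2c1=O | intermediate
11 | tert-butyl (4-formylphenyl) carbonate | CC(C)(C)OC(=O)Oc1ccc(C=O)cc1 | starting material
12 | {5,7-bis(benzyloxy)-2-[4-(benzyloxy)phenyl]-4-oxo-4H-chromen-3-yl}ketene | O=C=Cc1c(-c2ccc(OCc3ccccc3)cc2)oc2cc(OCc3ccccc3)cc(OCc3ccccc3)c2c1=O | intermediate
13 | tert-butyl 4-[(2R,3R)-3-{5,7-bis(benzyloxy)-2-[4-(benzyloxy)phenyl]-4-oxo-4H-chromen-3-yl}-4-oxooxetan-2-yl]phenyl carbonate (cis-β-lactone; 3R,4R in oxetan-2-one numbering) | O=C1[C@H](c2c(-c3ccc(OCc4ccccc4)cc3)oc3cc(OCc4ccccc4)cc(OCc4ccccc4)c3c2=O)[C@H](c2ccc(OC(=O)OC(C)(C)C)cc2)O1 | intermediate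
14 | 3,5-bis(benzyloxy)phenol | Oc1cc(OCc2ccccc2)cc(OCc2ccccc2)c1 | starting material
15 | (2R,3S)-2-{5,7-bis(benzyloxy)-2-[4-(benzyloxy)phenyl]-4-oxo-4H-chromen-3-yl}-3-[3,5-bis(benzyloxy)phenoxy]-3-{4-[(tert-butoxycarbonyl)oxy]phenyl}propanoic acid | OC(=O)[C@H](c1c(-c2ccc(OCc3ccccc3)cc2)oc2cc(OCc3ccccc3)cc(OCc3ccccc3)c2c1=O)[C@H](Oc1cc(OCc2ccccc2)cc(OCc2ccccc2)c1)c1ccc(OC(=O)OC(C)(C)C)cc1 | intermediate
16 | mixed anhydride of acid 15 with trifluoroacetic acid (2R,3S) | O=C(OC(=O)C(F)(F)F)[C@H](c1c(-c2ccc(OCc3ccccc3)cc2)oc2cc(OCc3ccccc3)cc(OCc3ccccc3)c2c1=O)[C@H](Oc1cc(OCc2ccccc2)cc(OCc2ccccc2)c1)c1ccc(OC(=O)OC(C)(C)C)cc1 | intermediate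
17 | tert-butyl 4-[(2S,3R)-5,7-bis(benzyloxy)-3-{5,7-bis(benzyloxy)-2-[4-(benzyloxy)phenyl]-4-oxo-4H-chromen-3-yl}-4-oxochroman-2-yl]phenyl carbonate (2,3-trans) | O=C1c2c(OCc3ccccc3)cc(OCc3ccccc3)cc2O[C@H](c2ccc(OC(=O)OC(C)(C)C)cc2)[C@H]1c1c(-c2ccc(OCc3ccccc3)cc2)oc2cc(OCc3ccccc3)cc(OCc3ccccc3)c2c1=O | intermediate
18 | (2S,3R)-5,7-bis(benzyloxy)-3-{5,7-bis(benzyloxy)-2-[4-(benzyloxy)phenyl]-4-oxo-4H-chromen-3-yl}-2-(4-hydroxyphenyl)chroman-4-one | O=C1c2c(OCc3ccccc3)cc(OCc3ccccc3)cc2O[C@H](c2ccc(O)cc2)[C@H]1c1c(-c2ccc(OCc3ccccc3)cc2)oc2cc(OCc3ccccc3)cc(OCc3ccccc3)c2c1=O | intermediate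
19 | (2S,3R)-5,7-dihydroxy-3-[5,7-dihydroxy-2-(4-hydroxyphenyl)-4-oxo-4H-chromen-3-yl]-2-(4-hydroxyphenyl)chroman-4-one (CNP0208264.1) | O=C1c2c(O)cc(O)cc2O[C@H](c2ccc(O)cc2)[C@H]1c1c(-c2ccc(O)cc2)oc2cc(O)cc(O)c2c1=O | target

**Step count and risks**

Total step count: 11. Longest linear sequence: 11 steps (1 to 19 through 3, 4, 6, 8, 9, 10, 13, 15, 17 and 18).

Steps most likely to fail:

Step 7. The aryl-substituted ketene may dimerise, its stabilised ammonium enolate may add only sluggishly to an aromatic aldehyde, or facial and cis selectivity may erode. The fallback replaces catalyst control by auxiliary control and sets out from acid 9. The acid is activated as its mixed pivalic anhydride (PivCl, Et3N) and joined to lithiated (R)-4-benzyl-2-oxazolidinone to give the imide (R)-4-benzyl-3-(2-{5,7-bis(benzyloxy)-2-[4-(benzyloxy)phenyl]-4-oxo-4H-chromen-3-yl}acetyl)oxazolidin-2-one F1. Its Z boron enolate (Bu2BOTf, iPr2NEt, CH2Cl2, −78 °C) should add to aldehyde 11 in an Evans syn aldol reaction to give the (2R,3R) adduct (R)-4-benzyl-3-[(2R,3R)-2-{5,7-bis(benzyloxy)-2-[4-(benzyloxy)phenyl]-4-oxo-4H-chromen-3-yl}-3-{4-[(tert-butoxycarbonyl)oxy]phenyl}-3-hydroxypropanoyl]oxazolidin-2-one F2. Brief treatment with LiOH/H2O2 at 0 °C should release (2R,3R)-2-{5,7-bis(benzyloxy)-2-[4-(benzyloxy)phenyl]-4-oxo-4H-chromen-3-yl}-3-{4-[(tert-butoxycarbonyl)oxy]phenyl}-3-hydroxypropanoic acid F3. Lactonisation through carboxyl activation (PhSO2Cl, pyridine, 0 °C), which retains the carbinol configuration, returns to the route at cis-lactone 13.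

Step 8. The phenoxide may deprotonate the lactone at C3 (epimerisation, or ring-opening elimination to the cinnamic acid), the benzylic carbon may ionise with loss of configuration or decarboxylation, or the carbonate may migrate to the phenoxide. The fallback forms the ether under neutral Mitsunobu conditions and sets out from lactone 13. Alcoholysis with allyl alcohol catalysed by La(OtBu)3 (acyl–oxygen cleavage, carbinol configuration retained) should give allyl (2R,3R)-2-{5,7-bis(benzyloxy)-2-[4-(benzyloxy)phenyl]-4-oxo-4H-chromen-3-yl}-3-{4-[(tert-butoxycarbonyl)oxy]phenyl}-3-hydroxypropanoate F4. Mitsunobu etherification with phenol 14 (PPh3, DIAD, toluene, 0 °C) inverts the carbinol carbon and should give allyl (2R,3S)-2-{5,7-bis(benzyloxy)-2-[4-(benzyloxy)phenyl]-4-oxo-4H-chromen-3-yl}-3-[3,5-bis(benzyloxy)phenoxy]-3-{4-[(tert-butoxycarbonyl)oxy]phenyl}propanoate F5. Deallylation with Pd(PPh3)4 and PhSiH3 in THF, which needs no base and so avoids β-elimination of the aryloxide, returns to the route at acid 15.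

Step 11. Hydrogenation may go too far (hydrogenolytic opening of the benzylic C2–O1 bond, saturation of the flavone double bond) or stall before the last benzyl groups are gone. The fallback sets out from 18 and cleaves the benzyl ethers by a Lewis acid with a cation scavenger instead of by reduction (BCl3, pentamethylbenzene, CH2Cl2, −78 °C; methanol quench), arriving directly at 19; no new compound is made (F0).

Further compounds
F1 | step 7 | (R)-4-benzyl-3-(2-{5,7-bis(benzyloxy)-2-[4-(benzyloxy)phenyl]-4-oxo-4H-chromen-3-yl}acetyl)oxazolidin-2-one | O=C(Cc1c(-c2ccc(OCc3ccccc3)cc2)oc2cc(OCc3ccccc3)cc(OCc3ccccc3)c2c1=O)N1[C@H](Cc2ccccc2)COC1=O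
F2 | step 7 | (R)-4-benzyl-3-[(2R,3R)-2-{5,7-bis(benzyloxy)-2-[4-(benzyloxy)phenyl]-4-oxo-4H-chromen-3-yl}-3-{4-[(tert-butoxycarbonyl)oxy]phenyl}-3-hydroxypropanoyl]oxazolidin-2-one | O=C([C@H](c1c(-c2ccc(OCc3ccccc3)cc2)oc2cc(OCc3ccccc3)cc(OCc3ccccc3)c2c1=O)[C@@H](O)c1ccc(OC(=O)OC(C)(C)C)cc1)N1[C@H](Cc2ccccc2)COC1=O
F3 | step 7 | (2R,3R)-2-{5,7-bis(benzyloxy)-2-[4-(benzyloxy)phenyl]-4-oxo-4H-chromen-3-yl}-3-{4-[(tert-butoxycarbonyl)oxy]phenyl}-3-hydroxypropanoic acid | OC(=O)[C@H](c1c(-c2ccc(OCc3ccccc3)cc2)oc2cc(OCc3ccccc3)cc(OCc3ccccc3)c2c1=O)[C@@H](O)c1ccc(OC(=O)OC(C)(C)C)cc1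
F4 | step 8 | allyl (2R,3R)-2-{5,7-bis(benzyloxy)-2-[4-(benzyloxy)phenyl]-4-oxo-4H-chromen-3-yl}-3-{4-[(tert-butoxycarbonyl)oxy]phenyl}-3-hydroxypropanoate | C=CCOC(=O)[C@H](c1c(-c2ccc(OCc3ccccc3)cc2)oc2cc(OCc3ccccc3)cc(OCc3ccccc3)c2c1=O)[C@@H](O)c1ccc(OC(=O)OC(C)(C)C)cc1
F5 | step 8 | allyl (2R,3S)-2-{5,7-bis(benzyloxy)-2-[4-(benzyloxy)phenyl]-4-oxo-4H-chromen-3-yl}-3-[3,5-bis(benzyloxy)phenoxy]-3-{4-[(tert-butoxycarbonyl)oxy]phenyl}propanoate | C=CCOC(=O)[C@H](c1c(-c2ccc(OCc3ccccc3)cc2)oc2cc(OCc3ccccc3)cc(OCc3ccccc3)c2c1=O)[C@H](Oc1cc(OCc2ccccc2)cc(OCc2ccccc2)c1)c1ccc(OC(=O)OC(C)(C)C)cc1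
F0 | step 11 | none | none
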